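**Plan**

1. Retrosynthetic cuts, in order: the seven phenols (masked as silyl ethers); the C4–vinyl bond of the Z-styryl group on benzene ring B (Suzuki coupling of a C4 triflate); the C3–C5' bond between dihydrofuran ring 1 and benzene ring D (decarboxylative arylation of a C3 acid); the C2'–C3' bond of dihydrofuran ring 2 (carbene C–H insertion); and the C3–C3a bond of ring 1, which leads back to a flavanone.
2. Enabling feature: ring 1 (O1–C2–C3–C3a–C7a) fused to ring B, with the S-configured C2 bearing a 4-hydroxyphenyl group, oxygen at C6 and a position C4 that can carry oxygen, is the chroman-4-one of (S)-naringenin short of one ring atom. Moving the ring B carbon from the carbonyl carbon to the α-carbon contracts the pyranone and leaves the carbonyl carbon as a C3 ester, the handle for the ring D aryl group.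
3. Forward order: naringenin is protected, contracted to ring 1 and converted into a C3 redox-active ester; ring 2 is closed on ring D starting from 5-bromo-o-vanillin; the halves are joined at C3–C5'; benzyl is then exchanged for triflate and methyl for silyl, the Z-styryl group is coupled on, and fluoride frees the phenols.
4. Stereochemistry: C2 comes from naringenin; C3 is set trans to the C2 aryl group by substrate control; C3' is set by a chiral dirhodium catalyst and C2' by acid equilibration to trans; the Z olefin comes from a Z-alkenylboronate coupled with retention.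

Key step: step 3

Assumptions: (S)-naringenin and tert-butyl(4-ethynylphenoxy)dimethylsilane are bought, the former enantiopure; Rh2(R-PTAD)4 is taken to give the (3R) series in step 10, and its mirror-image catalyst would be used if the sense of induction proved opposite.

Step 1
Reactants: 1 (S)-naringenin
Product: 2 (S)-5-hydroxy-7-methoxy-2-(4-methoxyphenyl)chroman-4-one
Conditions: TMSCHN2 (2.2 equiv), i-Pr2NEt, MeOH/MeCN, 0 °C to rt
Reagents that add atoms: (trimethylsilyl)diazomethane, C[Si](C)(C)C=[N+]=[N-]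
Why: O-Methylation of phenols by a diazoalkane should take only the acidic 7- and 4'-hydroxyls, since the 5-hydroxyl is held in a hydrogen bond to the C4 carbonyl, and without a strong base the flavanone should not open to the chalcone, so C2 stays S.

Step 2
Reactants: 2 (S)-5-hydroxy-7-methoxy-2-(4-methoxyphenyl)chroman-4-one
Product: 3 (S)-5-(benzyloxy)-7-methoxy-2-(4-methoxyphenyl)chroman-4-one
Conditions: BnBr, K2CO3, DMF, rt to 40 °C
Reagents that add atoms: benzyl bromide, BrCc1ccccc1
Why: Williamson etherification of the chelated 5-phenoxide, run with a carbonate base near room temperature so that C3 is hardly deprotonated and the retro-oxa-Michael opening to the chalcone, which would racemise C2, is kept down, gives a benzyl ether that keeps ring B electron-rich and can later be removed beside methyl ethers.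

Step 3
Reactants: 3 (S)-5-(benzyloxy)-7-methoxy-2-(4-methoxyphenyl)chroman-4-one
Product: 5 methyl (2S,3S)-4-(benzyloxy)-6-methoxy-2-(4-methoxyphenyl)-2,3-dihydrobenzofuran-3-carboxylate, via methyl enol ether 4 (not isolated)
Conditions: PhI(OAc)2 (1.2 equiv), conc. H2SO4, HC(OMe)3, 0 °C to rt
Reagents that add atoms: trimethyl orthoformate, COC(OC)OC
Why: Acid and trimethyl orthoformate turn the C4 ketone of 3 into its methyl enol ether 4, whose C3 attacks the trivalent iodine of PhI(OAc)2 anti to the C2 aryl group while methanol adds back at C4, giving a C4 dimethyl ketal with an equatorial C3–I(Ph)OAc bond. That bond is antiperiplanar to the ring bond C4–C4a, so the ring B carbon C4a moves from C4 to C3 as iodobenzene leaves (an oxidative 1,2-aryl shift, the hypervalent-iodine counterpart of the Tl(NO3)3 rearrangement of aryl ketones and flavanones in trimethyl orthoformate), and the dimethoxycarbenium ion left at the old C4 is demethylated to the methyl ester. Ring 1 thus arises by ring contraction through a phenonium-like bridged shift that forms C3–C3a, not by an exo or endo cyclisation. The new stereocentre C3 should come out trans to the C2 aryl group, (2S,3S), because the iodane enters anti to that group and the shift inverts C3, and because the α-ester centre can in any case equilibrate to the more stable trans isomer; C2 is not touched. The selectivity needed is migration of ring B rather than of the C2 aryl group (isoflavone) or simple elimination (flavone); the donor oxygens ortho and para to C4a, kept electron-releasing by the 5-benzyl ether, and the diequatorial arrangement of aryl group and iodane should secure it.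

Step 4
Reactants: 5 methyl (2S,3S)-4-(benzyloxy)-6-methoxy-2-(4-methoxyphenyl)-2,3-dihydrobenzofuran-3-carboxylate
Product: 6 (2S,3S)-4-(benzyloxy)-6-methoxy-2-(4-methoxyphenyl)-2,3-dihydrobenzofuran-3-carboxylic acid
Conditions: Me3SnOH, 1,2-dichloroethane, 80 °C; then 1 M HCl
Reagents that add atoms: trimethyltin hydroxide, C[Sn](C)(C)O
Why: Trimethyltin hydroxide cleaves the methyl ester by acyl substitution under nearly neutral conditions, which avoids the ester enolate that could expel the ring oxygen O1 (retro-oxa-Michael) and so endanger C2, while C3 can only settle in the trans arrangement it already has.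

Step 5
Reactants: 6 (2S,3S)-4-(benzyloxy)-6-methoxy-2-(4-methoxyphenyl)-2,3-dihydrobenzofuran-3-carboxylic acid
Product: 7 1,3-dioxoisoindolin-2-yl (2S,3S)-4-(benzyloxy)-6-methoxy-2-(4-methoxyphenyl)-2,3-dihydrobenzofuran-3-carboxylate
Conditions: N-hydroxyphthalimide, N,N'-diisopropylcarbodiimide, DMAP (cat.), CH2Cl2, rt
Reagents that add atoms: N-hydroxyphthalimide, ON1C(=O)c2ccccc2C1=O
Why: Carbodiimide coupling (Steglich-type esterification) with N-hydroxyphthalimide gives the redox-active ester needed for single-electron decarboxylation, and the C3 configuration is of no concern here because it is erased and set anew in step 12.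

Step 6
Reactants: 8 5-bromo-2-hydroxy-3-methoxybenzaldehyde; 9 4-methoxybenzyl chloride
Product: 10 5-bromo-3-methoxy-2-[(4-methoxybenzyl)oxy]benzaldehyde
Conditions: K2CO3, DMF, 50 °C
Reagents that add atoms: none
Why: Williamson etherification of the phenol next to the aldehyde installs the ether whose benzylic CH2 becomes C2' and whose 4-methoxyphenyl group becomes the C2' aryl group of ring 2.

Step 7
Reactants: 10 5-bromo-3-methoxy-2-[(4-methoxybenzyl)oxy]benzaldehyde; 11 1-bromo-3,5-dimethoxybenzene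
Product: 13 (±)-{5-bromo-3-methoxy-2-[(4-methoxybenzyl)oxy]phenyl}(3,5-dimethoxyphenyl)methanol, via 3,5-dimethoxyphenylmagnesium bromide 12 (not isolated)
Conditions: 11, Mg, THF, reflux; then 10, THF, 0 °C; aq. NH4Cl
Reagents that add atoms: none
Why: Grignard addition to the aldehyde at 0 °C, where the aryl bromide of 10 is inert, brings in the 3,5-dimethoxyphenyl group of C3'; the carbinol centre is racemic and is removed in the next step.

Step 8
Reactants: 13 (±)-{5-bromo-3-methoxy-2-[(4-methoxybenzyl)oxy]phenyl}(3,5-dimethoxyphenyl)methanol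
Product: 14 {5-bromo-3-methoxy-2-[(4-methoxybenzyl)oxy]phenyl}(3,5-dimethoxyphenyl)methanone
Conditions: MnO2, CH2Cl2, rt
Reagents that add atoms: none
Why: Oxidation of the doubly benzylic alcohol to the benzophenone with MnO2 should leave the 4-methoxybenzyl ether and the aryl bromide alone.

Step 9
Reactants: 14 {5-bromo-3-methoxy-2-[(4-methoxybenzyl)oxy]phenyl}(3,5-dimethoxyphenyl)methanone
Product: 15 {5-bromo-3-methoxy-2-[(4-methoxybenzyl)oxy]phenyl}(3,5-dimethoxyphenyl)methanone hydrazone (E/Z mixture)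
Conditions: N2H4·H2O, AcOH (cat.), EtOH, reflux
Reagents that add atoms: hydrazine, NN
Why: Acid-catalysed condensation of the diaryl ketone with hydrazine gives the free hydrazone, both geometric isomers of which lead to the same diazo compound.

Step 10
Reactants: 15 {5-bromo-3-methoxy-2-[(4-methoxybenzyl)oxy]phenyl}(3,5-dimethoxyphenyl)methanone hydrazone
Product: 17 (2S,3R)-5-bromo-3-(3,5-dimethoxyphenyl)-7-methoxy-2-(4-methoxyphenyl)-2,3-dihydrobenzofuran (cis), via diaryldiazomethane 16 (not isolated)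
Conditions: MnO2, CH2Cl2, rt, filtered; then Rh2(R-PTAD)4 (1 mol%; the dirhodium tetracarboxylate of (R)-N-phthaloyl-(1-adamantyl)glycine), CH2Cl2, 0 °C
Reagents that add atoms: none
Why: Dehydrogenation of the hydrazone by MnO2 gives the diaryldiazomethane, and its dirhodium carbene inserts into the activated benzylic C–H bond of the 4-methoxybenzyl ether (intramolecular 1,5 C–H insertion of a donor/donor carbene), closing ring 2 by the C2'–C3' bond, with the chiral carboxylate ligands setting C3' as R and the kinetic cis relationship to C2' (S).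

Step 11
Reactants: 17 (2S,3R)-5-bromo-3-(3,5-dimethoxyphenyl)-7-methoxy-2-(4-methoxyphenyl)-2,3-dihydrobenzofuran
Product: 18 (2R,3R)-5-bromo-3-(3,5-dimethoxyphenyl)-7-methoxy-2-(4-methoxyphenyl)-2,3-dihydrobenzofuran (trans)
Conditions: BF3·OEt2 (1 equiv), CH2Cl2, −20 °C to rt
Reagents that add atoms: none
Why: Lewis acid ionisation of the benzylic C2'–O1' bond to a 4-methoxybenzyl cation and re-closure by the tethered phenoxide is reversible, so C2' should equilibrate to the more stable trans isomer while C3', which is not involved, keeps its R configuration (acid-mediated cis-to-trans epimerisation of 2-aryl-2,3-dihydrobenzofurans).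

Step 12
Reactants: 7 1,3-dioxoisoindolin-2-yl (2S,3S)-4-(benzyloxy)-6-methoxy-2-(4-methoxyphenyl)-2,3-dihydrobenzofuran-3-carboxylate; 18 (2R,3R)-5-bromo-3-(3,5-dimethoxyphenyl)-7-methoxy-2-(4-methoxyphenyl)-2,3-dihydrobenzofuran
Product: 21 (2S,3S)-4-(benzyloxy)-3-[(2R,3R)-3-(3,5-dimethoxyphenyl)-7-methoxy-2-(4-methoxyphenyl)-2,3-dihydrobenzofuran-5-yl]-6-methoxy-2-(4-methoxyphenyl)-2,3-dihydrobenzofuran, via aryllithium 19 (not isolated), via arylzinc chloride 20 (not isolated)
Conditions: 18 (2 equiv), n-BuLi, THF, −78 °C; ZnCl2, −78 °C to rt; then 7, NiCl2·glyme (20 mol%), 4,4'-di-tert-butyl-2,2'-bipyridine (40 mol%), THF/DMF, rt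
Reagents that add atoms: none
Why: Nickel-catalysed decarboxylative Negishi-type arylation of a redox-active ester, in which bromine–lithium exchange and transmetalation give the arylzinc, low-valent nickel reduces the N-hydroxyphthalimide ester, loss of CO2 and phthalimide leaves a planar benzylic C3 radical, and the arylnickel captures it and forms the C3–C5' bond on the face away from the C2 aryl group, which should set C3 as S (trans) by substrate control.

Step 13
Reactants: 21 (2S,3S)-4-(benzyloxy)-3-[(2R,3R)-3-(3,5-dimethoxyphenyl)-7-methoxy-2-(4-methoxyphenyl)-2,3-dihydrobenzofuran-5-yl]-6-methoxy-2-(4-methoxyphenyl)-2,3-dihydrobenzofuran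
Product: 22 (2S,3S)-3-[(2R,3R)-3-(3,5-dimethoxyphenyl)-7-methoxy-2-(4-methoxyphenyl)-2,3-dihydrobenzofuran-5-yl]-6-methoxy-2-(4-methoxyphenyl)-2,3-dihydrobenzofuran-4-ol
Conditions: H2 (1 atm), Pd/C, EtOAc/MeOH, rt
Reagents that add atoms: none
Why: Hydrogenolysis of the aryl benzyl ether over palladium on carbon is expected to be much faster than cleavage of the cyclic benzylic C2–O1 and C2'–O1' bonds, as in the debenzylation of flavan polyphenols, and should free only the C4 phenol.

Step 14
Reactants: 22 (2S,3S)-3-[(2R,3R)-3-(3,5-dimethoxyphenyl)-7-methoxy-2-(4-methoxyphenyl)-2,3-dihydrobenzofuran-5-yl]-6-methoxy-2-(4-methoxyphenyl)-2,3-dihydrobenzofuran-4-ol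
Product: 23 (2S,3S)-3-[(2R,3R)-3-(3,5-dimethoxyphenyl)-7-methoxy-2-(4-methoxyphenyl)-2,3-dihydrobenzofuran-5-yl]-6-methoxy-2-(4-methoxyphenyl)-2,3-dihydrobenzofuran-4-yl trifluoromethanesulfonate
Conditions: Tf2O, pyridine, CH2Cl2, 0 °C
Reagents that add atoms: trifluoromethanesulfonic anhydride, O=S(=O)(OS(=O)(=O)C(F)(F)F)C(F)(F)F
Why: Sulfonylation of the single free phenol with triflic anhydride and pyridine turns the former 5-oxygen of naringenin into the leaving group for cross-coupling at C4.

Step 15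
Reactants: 23 (2S,3S)-3-[(2R,3R)-3-(3,5-dimethoxyphenyl)-7-methoxy-2-(4-methoxyphenyl)-2,3-dihydrobenzofuran-5-yl]-6-methoxy-2-(4-methoxyphenyl)-2,3-dihydrobenzofuran-4-yl trifluoromethanesulfonate
Product: 24 (2S,3S)-3-[(2R,3R)-3-(3,5-dihydroxyphenyl)-7-hydroxy-2-(4-hydroxyphenyl)-2,3-dihydrobenzofuran-5-yl]-6-hydroxy-2-(4-hydroxyphenyl)-2,3-dihydrobenzofuran-4-yl trifluoromethanesulfonate
Conditions: BBr3 (12 equiv), CH2Cl2, −78 °C to rt; then MeOH, H2O
Reagents that add atoms: none
Why: Lewis acid ether cleavage with BBr3 should remove the six methyl groups while the aryl triflate is inert to it, and it is done before any stilbene is present, any C2–O ionisation being reversible and returning the trans rings, which are the stable isomers.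

Step 16
Reactants: 24 (2S,3S)-3-[(2R,3R)-3-(3,5-dihydroxyphenyl)-7-hydroxy-2-(4-hydroxyphenyl)-2,3-dihydrobenzofuran-5-yl]-6-hydroxy-2-(4-hydroxyphenyl)-2,3-dihydrobenzofuran-4-yl trifluoromethanesulfonate
Product: 25 hexakis(tert-butyldimethylsilyl) ether of 24, with all six phenols silylated and the C4 triflate kept
Conditions: TBSCl, imidazole, DMF, rt
Reagents that add atoms: tert-butyldimethylsilyl chloride, CC(C)(C)[Si](C)(C)Cl
Why: Silylation of the six phenols with a silyl chloride and imidazole gives ethers that should withstand the mildly basic coupling and can be removed at the end with fluoride, so that the Z-stilbene never meets a Lewis acid.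

Step 17
Reactants: 26 tert-butyl(4-ethynylphenoxy)dimethylsilane
Product: 27 (Z)-tert-butyldimethyl{4-[2-(4,4,5,5-tetramethyl-1,3,2-dioxaborolan-2-yl)ethenyl]phenoxy}silane
Conditions: 26 (1.2 equiv), HBpin, [Rh(cod)Cl]2 (1.5 mol%), P(i-Pr)3 (6 mol%), Et3N, cyclohexane, rt
Reagents that add atoms: pinacolborane, CC1(C)OBOC1(C)C
Why: Rhodium-catalysed trans-hydroboration of a terminal alkyne, which runs through a rhodium vinylidene and so places boron and the aryl group cis, should give the (Z)-alkenylboronate with its phenol already in the silyl-protected form of the other six.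

Step 18
Reactants: 25 hexakis(tert-butyldimethylsilyl) ether triflate; 27 (Z)-tert-butyldimethyl{4-[2-(4,4,5,5-tetramethyl-1,3,2-dioxaborolan-2-yl)ethenyl]phenoxy}silane
Product: 28 heptakis(tert-butyldimethylsilyl) ether of the target
Conditions: Pd(OAc)2 (5 mol%), SPhos (10 mol%), K3PO4, THF/H2O, 40 °C
Reagents that add atoms: none
Why: Suzuki–Miyaura coupling of the aryl triflate with the alkenylboronate, with an electron-rich biaryl phosphine to help oxidative addition at the hindered C4 position, forms the C4–vinyl bond with retention of the Z geometry carried by the boronate.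

Step 19
Reactants: 28 heptakis(tert-butyldimethylsilyl) ether of the target
Product: 29 CNP0172909.2, (2S,3S)-3-[(2R,3R)-3-(3,5-dihydroxyphenyl)-7-hydroxy-2-(4-hydroxyphenyl)-2,3-dihydrobenzofuran-5-yl]-2-(4-hydroxyphenyl)-4-[(Z)-2-(4-hydroxyphenyl)ethenyl]-2,3-dihydrobenzofuran-6-ol
Conditions: TBAF, AcOH, THF, 0 °C to rt, argon, dark
Reagents that add atoms: none
Why: Fluoride cleaves the seven aryl silyl ethers (desilylation) under acetic acid buffering and with exclusion of air and light, conditions that should neither isomerise the Z olefin nor ionise the dihydrobenzofuran C2–O bonds.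

**Compound list**

1 | (S)-naringenin | O=C1C[C@@H](c2ccc(O)cc2)Oc2cc(O)cc(O)c21 | starting material
2 | (S)-5-hydroxy-7-methoxy-2-(4-methoxyphenyl)chroman-4-one | O=C1C[C@@H](c2ccc(OC)cc2)Oc2cc(OC)cc(O)c21 | intermediate
3 | (S)-5-(benzyloxy)-7-methoxy-2-(4-methoxyphenyl)chroman-4-one | O=C1C[C@@H](c2ccc(OC)cc2)Oc2cc(OC)cc(OCc3ccccc3)c21 | intermediate
4 | (S)-5-(benzyloxy)-4,7-dimethoxy-2-(4-methoxyphenyl)-2H-chromene (methyl enol ether, not isolated) | COC1=C[C@@H](c2ccc(OC)cc2)Oc2cc(OC)cc(OCc3ccccc3)c21 | intermediate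
5 | methyl (2S,3S)-4-(benzyloxy)-6-methoxy-2-(4-methoxyphenyl)-2,3-dihydrobenzofuran-3-carboxylate | c1ccccc1COc1cc(OC)cc2c1[C@H](C(=O)OC)[C@@H](c1ccc(OC)cc1)O2 | intermediate
6 | (2S,3S)-4-(benzyloxy)-6-methoxy-2-(4-methoxyphenyl)-2,3-dihydrobenzofuran-3-carboxylic acid | c1ccccc1COc1cc(OC)cc2c1[C@H](C(=O)O)[C@@H](c1ccc(OC)cc1)O2 | intermediate
7 | 1,3-dioxoisoindolin-2-yl (2S,3S)-4-(benzyloxy)-6-methoxy-2-(4-methoxyphenyl)-2,3-dihydrobenzofuran-3-carboxylate | c1ccccc1COc1cc(OC)cc2c1[C@H](C(=O)ON1C(=O)c3ccccc3C1=O)[C@@H](c1ccc(OC)cc1)O2 | intermediate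
8 | 5-bromo-2-hydroxy-3-methoxybenzaldehyde | COc1cc(Br)cc(C=O)c1O | starting material
9 | 4-methoxybenzyl chloride | COc1ccc(CCl)cc1 | starting material
10 | 5-bromo-3-methoxy-2-[(4-methoxybenzyl)oxy]benzaldehyde | COc1ccc(COc2c(OC)cc(Br)cc2C=O)cc1 | intermediate
11 | 1-bromo-3,5-dimethoxybenzene | COc1cc(Br)cc(OC)c1 | starting material
12 | 3,5-dimethoxyphenylmagnesium bromide (not isolated) | COc1cc([Mg]Br)cc(OC)c1 | intermediate
13 | (±)-{5-bromo-3-methoxy-2-[(4-methoxybenzyl)oxy]phenyl}(3,5-dimethoxyphenyl)methanol | COc1ccc(COc2c(OC)cc(Br)cc2C(O)c2cc(OC)cc(OC)c2)cc1 | intermediate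
14 | {5-bromo-3-methoxy-2-[(4-methoxybenzyl)oxy]phenyl}(3,5-dimethoxyphenyl)methanone | COc1ccc(COc2c(OC)cc(Br)cc2C(=O)c2cc(OC)cc(OC)c2)cc1 | intermediate
15 | {5-bromo-3-methoxy-2-[(4-methoxybenzyl)oxy]phenyl}(3,5-dimethoxyphenyl)methanone hydrazone (E/Z mixture) | COc1ccc(COc2c(OC)cc(Br)cc2C(=NN)c2cc(OC)cc(OC)c2)cc1 | intermediate
16 | 5-bromo-1-[diazo(3,5-dimethoxyphenyl)methyl]-3-methoxy-2-[(4-methoxybenzyl)oxy]benzene (not isolated) | COc1ccc(COc2c(OC)cc(Br)cc2C(=[N+]=[N-])c2cc(OC)cc(OC)c2)cc1 | intermediate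
17 | (2S,3R)-5-bromo-3-(3,5-dimethoxyphenyl)-7-methoxy-2-(4-methoxyphenyl)-2,3-dihydrobenzofuran (cis) | Brc1cc(OC)c2c(c1)[C@@H](c1cc(OC)cc(OC)c1)[C@@H](c1ccc(OC)cc1)O2 | intermediate
18 | (2R,3R)-5-bromo-3-(3,5-dimethoxyphenyl)-7-methoxy-2-(4-methoxyphenyl)-2,3-dihydrobenzofuran (trans) | Brc1cc(OC)c2c(c1)[C@@H](c1cc(OC)cc(OC)c1)[C@H](c1ccc(OC)cc1)O2 | intermediate
19 | [(2R,3R)-3-(3,5-dimethoxyphenyl)-7-methoxy-2-(4-methoxyphenyl)-2,3-dihydrobenzofuran-5-yl]lithium (not isolated) | [Li]c1cc(OC)c2c(c1)[C@@H](c1cc(OC)cc(OC)c1)[C@H](c1ccc(OC)cc1)O2 | intermediate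
20 | [(2R,3R)-3-(3,5-dimethoxyphenyl)-7-methoxy-2-(4-methoxyphenyl)-2,3-dihydrobenzofuran-5-yl]zinc chloride (not isolated) | Cl[Zn]c1cc(OC)c2c(c1)[C@@H](c1cc(OC)cc(OC)c1)[C@H](c1ccc(OC)cc1)O2 | intermediate
21 | (2S,3S)-4-(benzyloxy)-3-[(2R,3R)-3-(3,5-dimethoxyphenyl)-7-methoxy-2-(4-methoxyphenyl)-2,3-dihydrobenzofuran-5-yl]-6-methoxy-2-(4-methoxyphenyl)-2,3-dihydrobenzofuran | c1ccccc1COc1cc(OC)cc2c1[C@H](c1cc(OC)c3c(c1)[C@@H](c1cc(OC)cc(OC)c1)[C@H](c1ccc(OC)cc1)O3)[C@@H](c1ccc(OC)cc1)O2 | intermediate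
22 | (2S,3S)-3-[(2R,3R)-3-(3,5-dimethoxyphenyl)-7-methoxy-2-(4-methoxyphenyl)-2,3-dihydrobenzofuran-5-yl]-6-methoxy-2-(4-methoxyphenyl)-2,3-dihydrobenzofuran-4-ol | Oc1cc(OC)cc2c1[C@H](c1cc(OC)c3c(c1)[C@@H](c1cc(OC)cc(OC)c1)[C@H](c1ccc(OC)cc1)O3)[C@@H](c1ccc(OC)cc1)O2 | intermediate
23 | (2S,3S)-3-[(2R,3R)-3-(3,5-dimethoxyphenyl)-7-methoxy-2-(4-methoxyphenyl)-2,3-dihydrobenzofuran-5-yl]-6-methoxy-2-(4-methoxyphenyl)-2,3-dihydrobenzofuran-4-yl trifluoromethanesulfonate | O=S(=O)(Oc1cc(OC)cc2c1[C@H](c1cc(OC)c3c(c1)[C@@H](c1cc(OC)cc(OC)c1)[C@H](c1ccc(OC)cc1)O3)[C@@H](c1ccc(OC)cc1)O2)C(F)(F)F | intermediate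
24 | (2S,3S)-3-[(2R,3R)-3-(3,5-dihydroxyphenyl)-7-hydroxy-2-(4-hydroxyphenyl)-2,3-dihydrobenzofuran-5-yl]-6-hydroxy-2-(4-hydroxyphenyl)-2,3-dihydrobenzofuran-4-yl trifluoromethanesulfonate | O=S(=O)(Oc1cc(O)cc2c1[C@H](c1cc(O)c3c(c1)[C@@H](c1cc(O)cc(O)c1)[C@H](c1ccc(O)cc1)O3)[C@@H](c1ccc(O)cc1)O2)C(F)(F)F | intermediate
25 | hexakis(tert-butyldimethylsilyl) ether of 24: (2S,3S)-6-(silyloxy)-2-[4-(silyloxy)phenyl]-3-{(2R,3R)-7-(silyloxy)-3-[3,5-bis(silyloxy)phenyl]-2-[4-(silyloxy)phenyl]-2,3-dihydrobenzofuran-5-yl}-2,3-dihydrobenzofuran-4-yl trifluoromethanesulfonate, silyl = tert-butyldimethylsilyl | O=S(=O)(Oc1cc(O[Si](C)(C)C(C)(C)C)cc2c1[C@H](c1cc(O[Si](C)(C)C(C)(C)C)c3c(c1)[C@@H](c1cc(O[Si](C)(C)C(C)(C)C)cc(O[Si](C)(C)C(C)(C)C)c1)[C@H](c1ccc(O[Si](C)(C)C(C)(C)C)cc1)O3)[C@@H](c1ccc(O[Si](C)(C)C(C)(C)C)cc1)O2)C(F)(F)F | intermediate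
26 | tert-butyl(4-ethynylphenoxy)dimethylsilane | C#Cc1ccc(O[Si](C)(C)C(C)(C)C)cc1 | starting material
27 | (Z)-tert-butyldimethyl{4-[2-(4,4,5,5-tetramethyl-1,3,2-dioxaborolan-2-yl)ethenyl]phenoxy}silane | CC(C)(C)[Si](C)(C)Oc1ccc(/C=C\B2OC(C)(C)C(C)(C)O2)cc1 | intermediate
28 | heptakis(tert-butyldimethylsilyl) ether of the target (all seven phenols silylated, Z olefin) | CC(C)(C)[Si](C)(C)Oc1ccc(/C=C\c2cc(O[Si](C)(C)C(C)(C)C)cc3c2[C@H](c2cc(O[Si](C)(C)C(C)(C)C)c4c(c2)[C@@H](c2cc(O[Si](C)(C)C(C)(C)C)cc(O[Si](C)(C)C(C)(C)C)c2)[C@H](c2ccc(O[Si](C)(C)C(C)(C)C)cc2)O4)[C@@H](c2ccc(O[Si](C)(C)C(C)(C)C)cc2)O3)cc1 | intermediate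
29 | CNP0172909.2, (2S,3S)-3-[(2R,3R)-3-(3,5-dihydroxyphenyl)-7-hydroxy-2-(4-hydroxyphenyl)-2,3-dihydrobenzofuran-5-yl]-2-(4-hydroxyphenyl)-4-[(Z)-2-(4-hydroxyphenyl)ethenyl]-2,3-dihydrobenzofuran-6-ol | Oc1ccc(/C=C\c2cc(O)cc3c2[C@H](c2cc(O)c4c(c2)[C@@H](c2cc(O)cc(O)c2)[C@H](c2ccc(O)cc2)O4)[C@@H](c2ccc(O)cc2)O3)cc1 | target

**Step count and risks**

Total step count: 19 (steps 1–5 for the ring 1 half, 6–11 for the ring D half, 12 for the union, 13–16 and 18–19 for the end game, 17 for the boronate).
Longest linear sequence: 13 steps, from 8 through steps 6–16, 18 and 19 (12 steps from 1).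

Step 12 (decarboxylative arylation). After decarboxylation the benzylic C3 radical, or the alkylnickel formed from it, may lose the ring oxygen by β-aryloxy elimination and open ring 1, lose the C2 hydrogen by β-hydride elimination to a benzofuran, or dimerise. Capture by the arylnickel between the 4-benzyloxy group and the C2 aryl group may also be slow, and the arylzinc is consumed in excess. The fallback reverses the polarity of the union and needs neither redox-active ester nor organozinc: acid 6, as its caesium salt, and aryl bromide 18 would be joined directly by dual photoredox/nickel decarboxylative arylation (Ir[dF(CF3)ppy]2(dtbbpy)PF6, NiCl2·glyme, 4,4'-di-tert-butyl-2,2'-bipyridine, Cs2CO3, DMF, blue light, rt). There zerovalent nickel first inserts into the C–Br bond of 18, and the arylnickel then captures the C3 radical released by photo-oxidation of the carboxylate; the same approach anti to the C2 aryl group is expected. This fallback sets out from 6 (with 18) and comes back to the route at 21; it passes through no new compound (F0).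

Step 11 (epimerisation of C2'). Ionisation at C2' may be followed by loss of the C3' proton, which opens ring 2 to a triarylethene and, if reversible, erodes the enantiomeric purity set in step 10. It may also lead to intermolecular Friedel–Crafts alkylation of the electron-rich rings, or stop at a cis/trans mixture that is hard to separate. The fallback postpones the epimerisation to the demethylation and carries the cis series forward. It sets out from 17: bromine–lithium exchange and transmetalation as in step 12 would give the cis aryllithium F1 and the cis arylzinc chloride F2, whose nickel-catalysed coupling with 7 would give the benzyl ether with a cis ring 2 F3. Hydrogenolysis as in step 13 would then give the phenol F4, and triflation as in step 14 the triflate F5. Treatment of F5 with BBr3 as in step 15 would cleave the six methyl ethers and, through the same C2'–O1' ionisation under much stronger Lewis acid conditions, equilibrate C2' to trans, so that the route is rejoined at 24.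

Step 18 (Z-styryl coupling). Oxidative addition into the hindered, electron-rich C4 triflate may be slow, so that protodeboronation of the Z-alkenylboronate, Z-to-E isomerisation on palladium and base-induced loss of silyl groups compete. The fallback forms the same C4–C bond at the alkyne oxidation level and sets the geometry afterwards. It sets out from 25, which would be coupled with alkyne 26 itself in a Sonogashira reaction (Pd(PPh3)2Cl2, CuI, Et3N, DMF, 60 °C) to give the diarylalkyne F6. Syn semihydrogenation of F6 over Lindlar catalyst (Pd/CaCO3 poisoned with Pb(OAc)2, quinoline, H2 1 atm, EtOAc, rt) would give the Z olefin and return to the route at 28.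

**Further compounds**

F0 | step 12 | none | none
F1 | step 11 | [(2S,3R)-3-(3,5-dimethoxyphenyl)-7-methoxy-2-(4-methoxyphenyl)-2,3-dihydrobenzofuran-5-yl]lithium (cis) | [Li]c1cc(OC)c2c(c1)[C@@H](c1cc(OC)cc(OC)c1)[C@@H](c1ccc(OC)cc1)O2
F2 | step 11 | [(2S,3R)-3-(3,5-dimethoxyphenyl)-7-methoxy-2-(4-methoxyphenyl)-2,3-dihydrobenzofuran-5-yl]zinc chloride (cis) | Cl[Zn]c1cc(OC)c2c(c1)[C@@H](c1cc(OC)cc(OC)c1)[C@@H](c1ccc(OC)cc1)O2
F3 | step 11 | (2S,3S)-4-(benzyloxy)-3-[(2S,3R)-3-(3,5-dimethoxyphenyl)-7-methoxy-2-(4-methoxyphenyl)-2,3-dihydrobenzofuran-5-yl]-6-methoxy-2-(4-methoxyphenyl)-2,3-dihydrobenzofuran | c1ccccc1COc1cc(OC)cc2c1[C@H](c1cc(OC)c3c(c1)[C@@H](c1cc(OC)cc(OC)c1)[C@@H](c1ccc(OC)cc1)O3)[C@@H](c1ccc(OC)cc1)O2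
F4 | step 11 | (2S,3S)-3-[(2S,3R)-3-(3,5-dimethoxyphenyl)-7-methoxy-2-(4-methoxyphenyl)-2,3-dihydrobenzofuran-5-yl]-6-methoxy-2-(4-methoxyphenyl)-2,3-dihydrobenzofuran-4-ol | Oc1cc(OC)cc2c1[C@H](c1cc(OC)c3c(c1)[C@@H](c1cc(OC)cc(OC)c1)[C@@H](c1ccc(OC)cc1)O3)[C@@H](c1ccc(OC)cc1)O2
F5 | step 11 | (2S,3S)-3-[(2S,3R)-3-(3,5-dimethoxyphenyl)-7-methoxy-2-(4-methoxyphenyl)-2,3-dihydrobenzofuran-5-yl]-6-methoxy-2-(4-methoxyphenyl)-2,3-dihydrobenzofuran-4-yl trifluoromethanesulfonate | O=S(=O)(Oc1cc(OC)cc2c1[C@H](c1cc(OC)c3c(c1)[C@@H](c1cc(OC)cc(OC)c1)[C@@H](c1ccc(OC)cc1)O3)[C@@H](c1ccc(OC)cc1)O2)C(F)(F)F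
F6 | step 18 | heptakis(tert-butyldimethylsilyl) ether of the 4-[(4-hydroxyphenyl)ethynyl] analogue of the target (alkyne in place of the Z olefin) | CC(C)(C)[Si](C)(C)Oc1ccc(C#Cc2cc(O[Si](C)(C)C(C)(C)C)cc3c2[C@H](c2cc(O[Si](C)(C)C(C)(C)C)c4c(c2)[C@@H](c2cc(O[Si](C)(C)C(C)(C)C)cc(O[Si](C)(C)C(C)(C)C)c2)[C@H](c2ccc(O[Si](C)(C)C(C)(C)C)cc2)O4)[C@@H](c2ccc(O[Si](C)(C)C(C)(C)C)cc2)O3)cc1
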